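**Plan**

- Cuts (ent-kaurane numbering): C16=C17 by aldehyde α-methylenation; C15–C16 and C13–C16 by two Wittig one-carbon homologations of a C13 ketone; C8–C14 and C9–C11 by aldol and Michael addition to methyl vinyl ketone; C7–C8 and C7–O by carbonylative lactonisation; C9–C10 by enolate alkylation; ring A at C2–C3.
- Enabling feature: in the 6-oxabicyclo[3.2.1]octan-3-one (cyclohexanone C1–C2–C3–C4–C5–C10, bridged by O–C6H2 from C3 to C5) the ether carbon C3 is β to the C1 ketone. C2–C3 is therefore the bond an enol carbon forms with an oxolane oxocarbenium ion, and because C4 is quaternary that ion cannot lose a proton.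
- Forward order: the oxolane (C3–C6 and O) is made first from (R)-epichlorohydrin and carries an acetoacetate at C5. The key step closes ring A across it. A spiro α-keto-δ-lactone is then built at C10, ring C is annulated onto it, and the acrolein side chain comes last.
- Stereochemistry: C5 from (R)-epichlorohydrin; C3 by the cis-only bridging; C10 by alkylation on the face away from the overhanging C4 methyl; C9 and C8 by a reversible Michael/aldol sequence that should settle on the trans-fused ketol; C13 by equilibration of an aldehyde beside the bulky axial 8-silyloxy group.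

Key step: step 9

Remark: atom labels such as C5 or C20 follow ent-kaurane numbering of the target; the cyclopropane lactone of step 1 is taken to arise by epoxide opening before chloride displacement, the course that leads from the (R)-epoxide to the (1S,5R)-lactone.

**Route**

Step 1
Reactants: 1 (R)-epichlorohydrin; 2 dimethyl malonate
Product: 3 methyl (1S,5R)-2-oxo-3-oxabicyclo[3.1.0]hexane-1-carboxylate
Conditions: NaOMe (1.05 equiv), MeOH, 0 °C → reflux
Reagents that add atoms: dimethyl malonate 2, COC(=O)CC(=O)OC
Why: Malonate opens the epoxide at CH2, the chlorohydrin alkoxide re-closes to the transposed epoxide, and 3-exo-tet cyclopropanation (inversion at the former epoxide CH) followed by lactonisation gives the cis-fused cyclopropane lactone (tandem alkylation–lactonisation), so the future C5 comes from the chiral pool.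

Step 2
Reactants: 3 methyl (1S,5R)-2-oxo-3-oxabicyclo[3.1.0]hexane-1-carboxylate; 4 vinylmagnesium bromide
Product: 5 methyl (4R)-2-oxo-4-(prop-2-en-1-yl)oxolane-3-carboxylate (C3 epimers)
Conditions: CH2=CHMgBr (2.5 equiv), CuI (copper iodide, 0.25 equiv), THF, −40 → −20 °C; sat. aq. NH4Cl
Reagents that add atoms: vinylmagnesium bromide 4, C=C[Mg]Br
Why: Copper-catalysed homoconjugate addition of the Grignard reagent opens the doubly activated cyclopropane at its CH2 carbon (SN2-type, malonate-type enolate as leaving group) without touching the stereocentre, which now carries the allyl group (future C10 and C20).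

Step 3
Reactants: 5 methyl (4R)-2-oxo-4-(prop-2-en-1-yl)oxolane-3-carboxylate
Product: 6 (4R)-4-(prop-2-en-1-yl)oxolan-2-one
Conditions: LiCl (2 equiv), DMSO/H2O, 140 °C
Reagents that add atoms: none
Why: Krapcho demethoxycarbonylation (chloride attack on the methyl ester, loss of CO2, protonation) removes the activating ester and leaves the lactone, the stereocentre being remote from the carbanion.

Step 4
Reactants: 6 (4R)-4-(prop-2-en-1-yl)oxolan-2-one; 7 iodomethane
Product: 9 (4R)-3,3-dimethyl-4-(prop-2-en-1-yl)oxolan-2-one, via monomethyl lactone 8 (not isolated)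
Conditions: LiN(i-Pr)2 (1.1 equiv), THF, −78 °C, then MeI (1.2 equiv), −78 → −30 °C; recool, LiN(i-Pr)2 (1.3 equiv), then MeI (3 equiv), DMPU, −78 → 0 °C
Reagents that add atoms: iodomethane 7, CI
Why: Two successive lactone enolate alkylations at the only acidic position install the gem-dimethyl group (C18 and C19), so no new stereocentre remains.

Step 5
Reactants: 9 (4R)-3,3-dimethyl-4-(prop-2-en-1-yl)oxolan-2-one
Product: 10 (4R)-3,3-dimethyl-4-(prop-2-en-1-yl)oxolan-2-ol (anomers)
Conditions: i-Bu2AlH (1.15 equiv), CH2Cl2, −78 °C; Rochelle salt work-up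
Reagents that add atoms: none
Why: Half-reduction of a lactone by i-Bu2AlH at low temperature stops at the aluminium lactolate, and no ester is present yet to compete; the hemiacetal centre is inconsequential.

Step 6
Reactants: 10 (4R)-3,3-dimethyl-4-(prop-2-en-1-yl)oxolan-2-ol
Product: 11 (4R)-2-methoxy-3,3-dimethyl-4-(prop-2-en-1-yl)oxolane (anomers)
Conditions: MeOH, PPTS (0.05 equiv), 3 Å molecular sieves, rt
Reagents that add atoms: methanol, CO
Why: Acid-catalysed acetalisation of the lactol through its oxocarbenium ion (Fischer-type glycosidation) gives the methyl acetal that later serves as the cation precursor; the anomers are carried on together.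

Step 7
Reactants: 11 (4R)-2-methoxy-3,3-dimethyl-4-(prop-2-en-1-yl)oxolane
Product: 12 methyl 2-[(3R)-5-methoxy-4,4-dimethyloxolan-3-yl]acetate
Conditions: O3, CH2Cl2/MeOH (5:1), NaOH (2.5 M in MeOH, 5 equiv), −78 °C, stopped at the first blue colour; then water, rt
Reagents that add atoms: ozone, [O-][O+]=O; methanol, CO
Why: Ozonolysis in methanolic NaOH turns a terminal alkene directly into the one-carbon-shorter methyl ester (carbonyl oxide trapped by methanol, hemiacetal oxidised by ozone), so the ester appears only after the hydride step; the acetal is base-stable and reacts with ozone far more slowly than the alkene.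

Step 8
Reactants: 12 methyl 2-[(3R)-5-methoxy-4,4-dimethyloxolan-3-yl]acetate; 13 N-methoxy-N-methylacetamide
Product: 14 methyl 2-[(3R)-5-methoxy-4,4-dimethyloxolan-3-yl]-3-oxobutanoate (C10 and acetal epimers)
Conditions: LiN(i-Pr)2 (1.15 equiv), THF, −78 °C; N-methoxy-N-methylacetamide (1.3 equiv), −78 → −20 °C; sat. aq. NH4Cl
Reagents that add atoms: N-methoxy-N-methylacetamide 13, CC(=O)N(C)OC
Why: Claisen-type C-acylation of the ester lithium enolate by the N-methoxy-N-methylamide stops at the stable tetrahedral chelate, which releases the β-keto ester only on work-up; the new C10 centre is epimerisable and irrelevant.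

Step 9
Reactants: 14 methyl 2-[(3R)-5-methoxy-4,4-dimethyloxolan-3-yl]-3-oxobutanoate
Product: 17 methyl (1R,5S)-8,8-dimethyl-3-oxo-6-oxabicyclo[3.2.1]octane-2-carboxylate, via bis(trimethylsilyl) dienol ether 15 (not isolated), via silyl enol ether 16 (not isolated)
Conditions: Et3N (2.6 equiv), Me3SiOTf (2.5 equiv), CH2Cl2 (0.02 M), 0 °C; then −78 °C, Me3SiOTf (0.5 equiv), −78 → −20 °C; 1 M aq. HCl, rt
Reagents that add atoms: none
Why: Et3N/Me3SiOTf converts the β-keto ester into its 1,3-bis(trimethylsilyloxy)diene 15, and the extra Me3SiOTf then removes methoxide from the 2-methoxyoxolane as MeOSiMe3 to leave a cyclic oxocarbenium ion at C3, which the terminal diene carbon C2 attacks; loss of silicon from the C1 oxygen gives the silyl enol ether 16, hydrolysed on work-up. The closest known reaction type is the Mukaiyama-type γ-alkylation of acetoacetate bis-silyl dienol ethers by acetals under silyl triflate or Lewis acid catalysis, used here in its intramolecular form. The cyclohexanone (C1–C2–C3–C4–C5–C10) closes in the 6-(enolendo)-exo-trig mode, the C=O+ bond of the cation lying outside the new ring. The new stereocentre C3 is controlled by the tether: the three-atom chain anchored at C5 can reach C3 only on the face that carries it, so the ether bridge and the new ring are necessarily cis, and the configuration of the acetal carbon and of C10 is erased on the way. The step needs γ- rather than α-attack of the dienol ether, secured because bonding through C10 would make a four-membered ring, and it needs a cation that lives long enough, secured by the quaternary C4 (no proton to lose) and by high dilution against intermolecular capture.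

Step 10
Reactants: 17 methyl (1R,5S)-8,8-dimethyl-3-oxo-6-oxabicyclo[3.2.1]octane-2-carboxylate; 18 2,3-dibromopropene
Product: 19 methyl (1S,2R,5S)-2-(2-bromoprop-2-en-1-yl)-8,8-dimethyl-3-oxo-6-oxabicyclo[3.2.1]octane-2-carboxylate
Conditions: Cs2CO3 (1.5 equiv), 2,3-dibromopropene (1.5 equiv), DMF, 0 °C → rt
Reagents that add atoms: 2,3-dibromopropene 18, C=C(Br)CBr
Why: C-Alkylation of the cyclic β-keto ester enolate (SN2 at the allylic bromide) creates the quaternary C10; the electrophile should enter on the face of the O–CH2 bridge because the other face is covered by the C4 methyl that points over the three-carbon bridge, which puts C9 equatorial and the ester syn to that methyl as in the target.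

Step 11
Reactants: 19 methyl (1S,2R,5S)-2-(2-bromoprop-2-en-1-yl)-8,8-dimethyl-3-oxo-6-oxabicyclo[3.2.1]octane-2-carboxylate
Product: 20 2-(2-bromoprop-2-en-1-yl)-2-(hydroxymethyl)-8,8-dimethyl-6-oxabicyclo[3.2.1]octan-3-ol (C1, C2 and C5 of the bicycle as in 19; either carbinol epimer)
Conditions: LiAlH4 (2.5 equiv), THF, 0 °C; water/aq. NaOH work-up
Reagents that add atoms: none
Why: LiAlH4 reduces ester and ketone to the 1,3-diol while the vinyl bromide survives at 0 °C; the carbinol configuration at C1 does not matter because that centre is oxidised back in step 13.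

Step 12
Reactants: 20 bromoallyl diol; 21 carbon monoxide
Product: 22 3-hydroxy-8,8-dimethyl-5'-methylidenespiro[6-oxabicyclo[3.2.1]octane-2,3'-oxan]-6'-one (spiro centre C10 as in 19)
Conditions: Pd(PPh3)4 (0.05 equiv), CO (1 atm), Et3N (3 equiv), MeCN, 70 °C
Reagents that add atoms: carbon monoxide 21, [C-]#[O+]
Why: Carbonylative lactonisation: oxidative addition of the vinyl bromide to zerovalent palladium, CO insertion and capture of the acylpalladium by the primary C20 hydroxyl (faster than by the flanked secondary C1 hydroxyl) close the six-membered α-methylene lactone and bring in C7.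

Step 13
Reactants: 22 hydroxy α-methylene spirolactone
Product: 23 8,8-dimethyl-5'-methylidenespiro[6-oxabicyclo[3.2.1]octane-2,3'-oxane]-3,6'-dione
Conditions: Dess–Martin periodinane (1.5 equiv), NaHCO3, CH2Cl2, rt
Reagents that add atoms: none
Why: Dess–Martin oxidation returns the secondary alcohol to the C1 ketone under buffered, non-basic conditions that leave the α-methylene lactone alone.

Step 14
Reactants: 23 keto α-methylene spirolactone
Product: 24 8,8-dimethylspiro[6-oxabicyclo[3.2.1]octane-2,3'-oxane]-3,5',6'-trione (α-keto-δ-lactone)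
Conditions: O3, CH2Cl2, −78 °C; then PPh3 (1.2 equiv), −78 °C → rt
Reagents that add atoms: ozone, [O-][O+]=O
Why: Ozonolysis of the only alkene, a 1,1-disubstituted one, with reductive work-up unmasks the C8 ketone of the α-keto lactone.

Step 15
Reactants: 24 α-keto-δ-lactone; 25 methyl vinyl ketone
Product: 27 tetracyclic ketol (13-oxo 8-hydroxy compound with ring C closed), via Michael adduct 26 (not isolated)
Conditions: methyl vinyl ketone (1.2 equiv), Et3N (0.3 equiv), THF, 0 °C → rt; then DBU (0.3 equiv), 0 °C → rt
Reagents that add atoms: methyl vinyl ketone 25, C=CC(C)=O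
Why: Robinson-type annulation stopped at the ketol: the enolised 1,2-dicarbonyl adds through C9 to the enone (Michael addition, anti to the bulky C5 side of the spiro centre, C9 staying epimerisable), then the methyl ketone enolate closes onto the very electrophilic C8 ketone (6-enolexo aldol), and this reversible aldol should settle on the trans-fused ketol in which C7 and C10 are both equatorial on ring C and the 8-OH is axial, anti to 9-H.

Step 16
Reactants: 27 tetracyclic ketol
Product: 28 8-O-triethylsilyl ether of 27
Conditions: Et3SiOTf (1.5 equiv), 2,6-lutidine (3 equiv), CH2Cl2, −78 → 0 °C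
Reagents that add atoms: triethylsilyl trifluoromethanesulfonate, CC[Si](CC)(CC)OS(=O)(=O)C(F)(F)F
Why: Silylation of the tertiary alcohol with the silyl triflate blocks retro-aldol cleavage under the basic ylide and supplies the bulky axial group that later biases C13.

Step 17
Reactants: 28 silyl-protected ketol; 29 (methoxymethyl)triphenylphosphonium chloride
Product: 32 13-formyl compound with the formyl group equatorial and trans to the 8-silyloxy group, via enol ether 30 (not isolated), via axial aldehyde 31 (not isolated)
Conditions: MeOCH2PPh3Cl (1.6 equiv), KN(SiMe3)2 (1.5 equiv), THF, −78 → 0 °C; then PPTS, THF/H2O, 45 °C; then DBU (0.2 equiv), CH2Cl2, rt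
Reagents that add atoms: (methoxymethyl)triphenylphosphonium chloride 29, COC[P+](c1ccccc1)(c1ccccc1)c1ccccc1.[Cl-]; water, O
Why: Wittig methoxymethylenation of the unhindered C13 ketone (the C1 ketone is flanked by the quaternary C10 and the lactone is inert), mild hydrolysis of the enol ether and base equilibration give the homologated aldehyde with C13 set under thermodynamic control, the formyl group avoiding the 1,3-diaxial contact with the axial 8-silyloxy group.

Step 18
Reactants: 32 equatorial aldehyde; 29 (methoxymethyl)triphenylphosphonium chloride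
Product: 34 13-(2-oxoethyl) hydroxy aldehyde with 8-OH free, via enol ether 33 (not isolated)
Conditions: MeOCH2PPh3Cl (2.0 equiv), KN(SiMe3)2 (1.9 equiv), THF, −78 → 0 °C; then 2 M aq. HCl, THF, rt
Reagents that add atoms: (methoxymethyl)triphenylphosphonium chloride 29, COC[P+](c1ccccc1)(c1ccccc1)c1ccccc1.[Cl-]; water, O
Why: A second Wittig methoxymethylenation is selective for the aldehyde over the hindered ketone, and aqueous acid hydrolyses the enol ether and the silyl ether in one operation; C13 can no longer epimerise once C16 is a CH2 group.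

Step 19
Reactants: 34 hydroxy aldehyde; 35 formaldehyde
Product: 36 CNP0525385.1
Conditions: aq. formaldehyde (37%, 1.5 equiv), pyrrolidine (0.2 equiv), propionic acid (0.2 equiv), i-PrOH, 45 °C
Reagents that add atoms: formaldehyde 35, C=O
Why: Amine-catalysed α-methylenation of the aldehyde (Mannich condensation with formaldehyde through the enamine, then elimination) builds the 2-substituted acrolein; the hindered C1 ketone should not form an enamine under these conditions and no stereocentre is affected.

**Compound list**

1 | (R)-epichlorohydrin, (2R)-2-(chloromethyl)oxirane | ClC[C@H]1CO1 | starting material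
2 | dimethyl malonate | COC(=O)CC(=O)OC | starting material
3 | methyl (1S,5R)-2-oxo-3-oxabicyclo[3.1.0]hexane-1-carboxylate | COC(=O)[C@]12C[C@H]1COC2=O | intermediate
4 | vinylmagnesium bromide | C=C[Mg]Br | starting material
5 | methyl (4R)-2-oxo-4-(prop-2-en-1-yl)oxolane-3-carboxylate (C3 epimers) | C=CC[C@H]1COC(=O)C1C(=O)OC | intermediate
6 | (4R)-4-(prop-2-en-1-yl)oxolan-2-one | C=CC[C@H]1COC(=O)C1 | intermediate
7 | iodomethane | CI | starting material
8 | (4R)-3-methyl-4-(prop-2-en-1-yl)oxolan-2-one (C3 epimers, expected mainly trans; not isolated) | C=CC[C@H]1COC(=O)C1C | intermediate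
9 | (4R)-3,3-dimethyl-4-(prop-2-en-1-yl)oxolan-2-one | C=CC[C@H]1COC(=O)C1(C)C | intermediate
10 | (4R)-3,3-dimethyl-4-(prop-2-en-1-yl)oxolan-2-ol (anomers) | C=CC[C@H]1COC(O)C1(C)C | intermediate
11 | (4R)-2-methoxy-3,3-dimethyl-4-(prop-2-en-1-yl)oxolane (anomers) | C=CC[C@H]1COC(OC)C1(C)C | intermediate
12 | methyl 2-[(3R)-5-methoxy-4,4-dimethyloxolan-3-yl]acetate (anomers) | COC(=O)C[C@H]1COC(OC)C1(C)C | intermediate
13 | N-methoxy-N-methylacetamide | CC(=O)N(C)OC | starting material
14 | methyl 2-[(3R)-5-methoxy-4,4-dimethyloxolan-3-yl]-3-oxobutanoate (C10 and acetal epimers) | COC(=O)C(C(C)=O)[C@H]1COC(OC)C1(C)C | intermediate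
15 | bis(trimethylsilyl) dienol ether of 14, 1-methoxy-2-[(3S)-5-methoxy-4,4-dimethyloxolan-3-yl]-1,3-bis(trimethylsilyloxy)buta-1,3-diene (not isolated) | C=C(O[Si](C)(C)C)C(=C(OC)O[Si](C)(C)C)[C@H]1COC(OC)C1(C)C | intermediate
16 | methyl 8,8-dimethyl-3-(trimethylsilyloxy)-6-oxabicyclo[3.2.1]oct-2-ene-2-carboxylate, bridgeheads as in 17 (not isolated) | COC(=O)C1=C(O[Si](C)(C)C)C[C@@H]2OC[C@H]1C2(C)C | intermediate
17 | methyl (1R,5S)-8,8-dimethyl-3-oxo-6-oxabicyclo[3.2.1]octane-2-carboxylate (C2 epimers and enol) | COC(=O)C1C(=O)C[C@@H]2OC[C@H]1C2(C)C | intermediate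
18 | 2,3-dibromopropene | C=C(Br)CBr | starting material
19 | methyl (1S,2R,5S)-2-(2-bromoprop-2-en-1-yl)-8,8-dimethyl-3-oxo-6-oxabicyclo[3.2.1]octane-2-carboxylate (bromoallyl group on the face of the O–CH2 bridge) | C=C(Br)C[C@]1(C(=O)OC)C(=O)C[C@@H]2OC[C@H]1C2(C)C | intermediate
20 | 2-(2-bromoprop-2-en-1-yl)-2-(hydroxymethyl)-8,8-dimethyl-6-oxabicyclo[3.2.1]octan-3-ol (C1, C2, C5 as in 19; carbinol epimers) | C=C(Br)C[C@]1(CO)C(O)C[C@@H]2OC[C@H]1C2(C)C | intermediate
21 | carbon monoxide | [C-]#[O+] | starting material
22 | 3-hydroxy-8,8-dimethyl-5'-methylidenespiro[6-oxabicyclo[3.2.1]octane-2,3'-oxan]-6'-one (lactone CH2O syn to the bridge methyl; carbinol epimers) | C=C1C[C@]2(COC1=O)C(O)C[C@@H]3OC[C@H]2C3(C)C | intermediate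
23 | 8,8-dimethyl-5'-methylidenespiro[6-oxabicyclo[3.2.1]octane-2,3'-oxane]-3,6'-dione | C=C1C[C@]2(COC1=O)C(=O)C[C@@H]3OC[C@H]2C3(C)C | intermediate
24 | 8,8-dimethylspiro[6-oxabicyclo[3.2.1]octane-2,3'-oxane]-3,5',6'-trione (α-keto-δ-lactone) | O=C1C[C@]2(COC1=O)C(=O)C[C@@H]3OC[C@H]2C3(C)C | intermediate
25 | methyl vinyl ketone | C=CC(C)=O | starting material
26 | 8,8-dimethyl-4'-(3-oxobutyl)spiro[6-oxabicyclo[3.2.1]octane-2,3'-oxane]-3,5',6'-trione, side chain at C9 anti to C5 (not isolated) | CC(=O)CC[C@@H]1C(=O)C(=O)OC[C@]12C(=O)C[C@@H]3OC[C@H]2C3(C)C | intermediate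
27 | tetracyclic ketol: ring C closed, C13 ketone, 8-OH axial and anti to 9-H, lactone and ring C trans-fused, C10 and ring A as in the target | O=C1CC[C@H]2[C@]3(COC(=O)[C@]2(O)C1)C(=O)C[C@@H]4OC[C@H]3C4(C)C | intermediate
28 | 8-O-triethylsilyl ether of 27 | O=C1CC[C@H]2[C@]3(COC(=O)[C@]2(O[Si](CC)(CC)CC)C1)C(=O)C[C@@H]4OC[C@H]3C4(C)C | intermediate
29 | (methoxymethyl)triphenylphosphonium chloride | COC[P+](c1ccccc1)(c1ccccc1)c1ccccc1.[Cl-] | starting material
30 | 13-(methoxymethylidene) enol ether of 28 (E/Z; not isolated) | COC=C1CC[C@H]2[C@]3(COC(=O)[C@]2(O[Si](CC)(CC)CC)C1)C(=O)C[C@@H]4OC[C@H]3C4(C)C | intermediate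
31 | 13-formyl compound, formyl axial and cis to the 8-silyloxy group (not isolated) | O=C[C@H]1CC[C@H]2[C@]3(COC(=O)[C@]2(O[Si](CC)(CC)CC)C1)C(=O)C[C@@H]4OC[C@H]3C4(C)C | intermediate
32 | 13-formyl compound, formyl equatorial and trans to the 8-silyloxy group (C13 as in the target) | O=C[C@@H]1CC[C@H]2[C@]3(COC(=O)[C@]2(O[Si](CC)(CC)CC)C1)C(=O)C[C@@H]4OC[C@H]3C4(C)C | intermediate
33 | 13-(2-methoxyethenyl) enol ether from 32 (E/Z; not isolated) | COC=C[C@@H]1CC[C@H]2[C@]3(COC(=O)[C@]2(O[Si](CC)(CC)CC)C1)C(=O)C[C@@H]4OC[C@H]3C4(C)C | intermediate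
34 | 13-(2-oxoethyl) hydroxy aldehyde, 8-OH free, all stereocentres as in the target | O=CC[C@@H]1CC[C@H]2[C@]3(COC(=O)[C@]2(O)C1)C(=O)C[C@@H]4OC[C@H]3C4(C)C | intermediate
35 | formaldehyde | C=O | starting material
36 | CNP0525385.1 | C=C(C=O)[C@@H]1CC[C@H]2[C@]3(COC(=O)[C@]2(O)C1)C(=O)C[C@@H]1OC[C@H]3C1(C)C | target

**Step count and risks**

Total step count: 19. Longest linear sequence: 19 steps from (R)-epichlorohydrin 1; the route is fully linear.

Steps most likely to fail:

Step 9. The tethered dienol ether may not reach the cation: the oxolane has to hold the C5 side chain pseudo-axial, and if that folding is slow the oxocarbenium ion is captured by a second molecule or simply returns as lactol on work-up. The fallback sets out from 14 and comes back at 17; it makes the C2–C3 bond by aldol condensation and closes the ether bridge last. Aqueous acid (1 M HCl, THF) hydrolyses the acetal to the lactol methyl 2-[(3R)-5-hydroxy-4,4-dimethyloxolan-3-yl]-3-oxobutanoate F1. Piperidinium acetate in toluene at 60 °C then condenses the acetoacetate methyl group with the open-chain, non-enolisable aldehyde in a six-membered aldol condensation, giving the hydroxy enone methyl (6R)-6-(hydroxymethyl)-5,5-dimethyl-2-oxocyclohex-3-ene-1-carboxylate F2. Catalytic DBU in THF adds the hydroxymethyl group to the enone β-carbon (5-exo oxa-Michael addition, possible only cis) and returns 17.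

Step 15. Ring closure under thermodynamic control may stop at the cis-fused ketol, or run on to loss of water from the β-hydroxy ketone. The fallback sets out from 24 and comes back at 27; it forms the two ring C bonds separately and sets C8 by an intermolecular addition. Allyl bromide with K2CO3 in acetone (directly, or through Claisen rearrangement of the O-allyl enol ether on warming) gives the C9-allyl keto lactone 8,8-dimethyl-4'-(prop-2-en-1-yl)spiro[6-oxabicyclo[3.2.1]octane-2,3'-oxane]-3,5',6'-trione F3, whose C9 is still epimerisable and should place the allyl group anti to C5. Zinc-mediated Barbier addition of 2-methoxyallyl bromide (C=C(OC)CBr; Zn dust, THF/aq. NH4Cl) to the C8 ketone, anti to the neighbouring allyl group, gives the tertiary alcohol with 8-OH anti to 9-H, 5'-hydroxy-5'-(2-methoxyprop-2-en-1-yl)-8,8-dimethyl-4'-(prop-2-en-1-yl)spiro[6-oxabicyclo[3.2.1]octane-2,3'-oxane]-3,6'-dione F4. Ring-closing metathesis with second-generation Grubbs catalyst in toluene at 80 °C closes ring C to the cyclic enol ether, the 13-methoxy-12-ene analogue of 27, F5. Oxalic acid in wet THF hydrolyses it to 27.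

Step 10. Facial selectivity at the quaternary C10 may be low or reversed if the O–CH2 bridge shields the enolate more than the C4 methyl does. The fallback sets out from 19 as obtained (either C10 epimer or the mixture) and comes back at 23; it inverts the order in which the two C10 substituents arrive, so that C20 takes the face the electrophile prefers. Krapcho demethoxycarbonylation (LiCl, wet DMSO, 150 °C) gives the ketone 2-(2-bromoprop-2-en-1-yl)-8,8-dimethyl-6-oxabicyclo[3.2.1]octan-3-one F6. Me3SiCl and Et3N in DMF at 100 °C give the more substituted (thermodynamic) silyl enol ether 2-(2-bromoprop-2-en-1-yl)-8,8-dimethyl-3-(trimethylsilyloxy)-6-oxabicyclo[3.2.1]oct-2-ene F7. Mukaiyama aldol hydroxymethylation with aqueous formaldehyde and Yb(OTf)3 (0.1 equiv) in THF gives the keto alcohol 2-(2-bromoprop-2-en-1-yl)-2-(hydroxymethyl)-8,8-dimethyl-6-oxabicyclo[3.2.1]octan-3-one F8. Carbonylative lactonisation under the conditions of step 12 then gives 23 directly.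

Further compounds
F1 | step 9 | methyl 2-[(3R)-5-hydroxy-4,4-dimethyloxolan-3-yl]-3-oxobutanoate | COC(=O)C(C(C)=O)[C@H]1COC(O)C1(C)C
F2 | step 9 | methyl (6R)-6-(hydroxymethyl)-5,5-dimethyl-2-oxocyclohex-3-ene-1-carboxylate | COC(=O)C1C(=O)C=CC(C)(C)[C@@H]1CO
F3 | step 15 | 8,8-dimethyl-4'-(prop-2-en-1-yl)spiro[6-oxabicyclo[3.2.1]octane-2,3'-oxane]-3,5',6'-trione | C=CC[C@@H]1C(=O)C(=O)OC[C@]12C(=O)C[C@@H]3OC[C@H]2C3(C)C
F4 | step 15 | 5'-hydroxy-5'-(2-methoxyprop-2-en-1-yl)-8,8-dimethyl-4'-(prop-2-en-1-yl)spiro[6-oxabicyclo[3.2.1]octane-2,3'-oxane]-3,6'-dione | C=CC[C@@H]1[C@@](O)(CC(=C)OC)C(=O)OC[C@]12C(=O)C[C@@H]3OC[C@H]2C3(C)C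
F5 | step 15 | 13-methoxy-12-ene enol ether analogue of ketol 27 | COC1=CC[C@H]2[C@]3(COC(=O)[C@]2(O)C1)C(=O)C[C@@H]4OC[C@H]3C4(C)C
F6 | step 10 | 2-(2-bromoprop-2-en-1-yl)-8,8-dimethyl-6-oxabicyclo[3.2.1]octan-3-one (C2 epimers) | C=C(Br)CC1C(=O)C[C@@H]2OC[C@H]1C2(C)C
F7 | step 10 | 2-(2-bromoprop-2-en-1-yl)-8,8-dimethyl-3-(trimethylsilyloxy)-6-oxabicyclo[3.2.1]oct-2-ene | C=C(Br)CC1=C(O[Si](C)(C)C)C[C@@H]2OC[C@H]1C2(C)C
F8 | step 10 | 2-(2-bromoprop-2-en-1-yl)-2-(hydroxymethyl)-8,8-dimethyl-6-oxabicyclo[3.2.1]octan-3-one (hydroxymethyl syn to the bridge methyl) | C=C(Br)C[C@]1(CO)C(=O)C[C@@H]2OC[C@H]1C2(C)C
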